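**Plan**
The target, 5,7-dihydroxy-2-tridecylchromone, is achiral, so no stereochemistry has to be set.
Enabling feature: O1 (on C8a) and the oxygens on C5 and C7 of ring A (the benzene ring) lie ortho, ortho and para to the C4 carbonyl, the pattern of a 2,4,6-trifluorobenzoyl group, so all three aryl C–O bonds can come from fluoride displacement.
Retrosynthesis: cut C5–O and C7–O back to C–F, then cut O1–C8a of ring B (the pyranone) back to C–F plus a 1,3-diketone, then cut C3–C4 between an acid chloride and a methyl ketone.
Forward: the chain is joined to the arene by enolate C-acylation (C3–C4), ring B closes onto ring A through O1–C8a, the two remaining fluorides are exchanged for benzyloxy groups, and the benzyl groups are removed.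

Key step: step 2

Remark: diketone 4 is drawn as the diketo tautomer, although it should exist largely as the chelated enol; this does not affect the chemistry.

**Route**

Step 1
Reactants: 1 pentadecan-2-one; 2 2,4,6-trifluorobenzoyl chloride
Product: 4 1-(2,4,6-trifluorophenyl)hexadecane-1,3-dione, via lithium pentadec-1-en-2-olate 3 (not isolated)
Conditions: LiN(iPr)2 (2.1 equiv), 1 (2.0 equiv), THF, −78 °C; then 2 (1.0 equiv), −78 °C; cold 1 M HCl
Reagents that add atoms: none
Why: Kinetic deprotonation of the methyl ketone by the hindered lithium amide at −78 °C gives the less substituted enolate 3, whose carbon attacks the very electrophilic acid chloride in a Claisen-type C-acylation; the second equivalent of 3 takes up the acidic proton of the product, which is thereby held as its unreactive enolate until the cold acid quench.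

Step 2
Reactants: 4 1-(2,4,6-trifluorophenyl)hexadecane-1,3-dione
Product: 5 5,7-difluoro-2-tridecylchromone
Conditions: K2CO3 (2 equiv), dry DMF, 25 → 60 °C
Reagents that add atoms: none
Why: K2CO3 removes a proton from the methylene between the two carbonyls, and the enolate oxygen on the tridecyl-bearing carbon adds to one of the two equivalent fluorine-bearing ortho carbons to give a Meisenheimer anion stabilised by the aroyl carbonyl and the other fluorines; loss of fluoride restores the arene and forms O1–C8a. This is an intramolecular nucleophilic aromatic substitution by addition–elimination, the closest known type being the base-mediated cyclisation of 1-(2-fluoroaryl)-1,3-diketones to chromones. Ring B is the only ring closed: a six-membered closure onto a trigonal carbon, which is a 6-endo-trig conjugate addition to the C8a=C4a bond activated by C4=O, followed by loss of the fluoride that lies outside the new ring. No stereocentre is formed. The selectivity needed is O- over C-cyclisation: the central carbon of the monoenolate could only form a four-membered ring, and the chain CH2 next to the alkyl carbonyl, whose attack would give a carbocycle, is not deprotonated by carbonate, so oxygen attack is the only open path. The symmetric arene leaves no regiochemical choice, and the C5 and C7 fluorides of the product stay activated by the C4 carbonyl for the next step.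

Step 3
Reactants: 5 5,7-difluoro-2-tridecylchromone; 6 benzyl alcohol
Product: 9 5,7-bis(benzyloxy)-2-tridecylchromone, via sodium benzyloxide 7 (not isolated), via 7-benzyloxy-5-fluoro-2-tridecylchromone 8 (not isolated)
Conditions: 6 (2.5 equiv), NaH (2.4 equiv), THF, 0 °C; then 5, THF–DMF, 0 → 50 °C
Reagents that add atoms: none
Why: The fluorides on C7 (para) and C5 (ortho) are both conjugated to the C4 carbonyl through C4a, so benzyloxide adds at each carbon to give a carbonyl-stabilised Meisenheimer anion and fluoride leaves (nucleophilic aromatic substitution, expected first at C7 in the dipolar medium, either order converging on 9), while the C2 alkyl group disfavours the reversible conjugate addition at C2.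

Step 4
Reactants: 9 5,7-bis(benzyloxy)-2-tridecylchromone
Product: 10 5,7-dihydroxy-2-tridecylchromone
Conditions: BCl3 (5 equiv), C6HMe5 (6 equiv), CH2Cl2, −78 → 0 °C; then MeOH, H2O
Reagents that add atoms: none
Why: Lewis-acid cleavage of aryl benzyl ethers: BCl3 binds the ether oxygens (the C5 ether helped by chelation to the C4 carbonyl) and breaks the benzyl–oxygen bonds at low temperature, pentamethylbenzene trapping the benzyl cation by Friedel–Crafts alkylation so that it cannot attack C6 or C8 of ring A, and aqueous methanol then frees the phenols from boron without touching the pyranone double bond.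

**Compound list**
1 | pentadecan-2-one | CCCCCCCCCCCCCC(C)=O | starting material
2 | 2,4,6-trifluorobenzoyl chloride | O=C(Cl)c1c(F)cc(F)cc1F | starting material
3 | lithium pentadec-1-en-2-olate | [Li+].[O-]C(=C)CCCCCCCCCCCCC | intermediate (not isolated)
4 | 1-(2,4,6-trifluorophenyl)hexadecane-1,3-dione | CCCCCCCCCCCCCC(=O)CC(=O)c1c(F)cc(F)cc1F | intermediate
5 | 5,7-difluoro-2-tridecylchromone (5,7-difluoro-2-tridecyl-4H-chromen-4-one) | CCCCCCCCCCCCCc1cc(=O)c2c(F)cc(F)cc2o1 | intermediate
6 | benzyl alcohol | OCc1ccccc1 | starting material
7 | sodium benzyloxide | [Na+].[O-]Cc1ccccc1 | intermediate (not isolated)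
8 | 7-benzyloxy-5-fluoro-2-tridecylchromone | CCCCCCCCCCCCCc1cc(=O)c2c(F)cc(OCc3ccccc3)cc2o1 | intermediate (not isolated)
9 | 5,7-bis(benzyloxy)-2-tridecylchromone | CCCCCCCCCCCCCc1cc(=O)c2c(OCc3ccccc3)cc(OCc3ccccc3)cc2o1 | intermediate
10 | 5,7-dihydroxy-2-tridecylchromone (5,7-dihydroxy-2-tridecyl-4H-chromen-4-one) | CCCCCCCCCCCCCc1cc(=O)c2c(O)cc(O)cc2o1 | target

**Totals and risks**
Total step count: 4. Longest linear sequence: 4 steps (1 → 4 → 5 → 9 → 10).

Steps most likely to fail, riskiest first:

Step 3. The alkoxide may add reversibly at C2 and open the pyranone, may deprotonate the chain CH2 next to C2 and so slow the substitution, or the second displacement may stall. The fallback brings the oxygens in before the pyranone exists, so that the chromone never meets an alkoxide. It sets out from 2 and comes back at 9. Acid chloride 2 is treated with three equivalents of sodium benzyloxide 7 in THF–DMF at 0 °C. Acyl substitution followed by displacement of the para and one ortho fluoride should give benzyl 2,4-bis(benzyloxy)-6-fluorobenzoate F1, the limited amount of alkoxide and the low temperature sparing the last ortho fluoride. Crossed Claisen condensation of F1 with two equivalents of enolate 3 (THF, −78 → 0 °C) should give 1-[2,4-bis(benzyloxy)-6-fluorophenyl]hexadecane-1,3-dione F2. Heating F2 with K2CO3 in DMF closes O1–C8a by the same fluoride displacement as in step 2 and delivers 9.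

Step 1. The enolate may be acylated on oxygen, proton exchange with liberated ketone may scramble the enolate regiochemistry, or the product enolate may be acylated a second time. The fallback replaces acylation by aldol addition and oxidation; it sets out from 3 and comes back at 4. Enolate 3 is added at −78 °C to commercial 2,4,6-trifluorobenzaldehyde (O=Cc1c(F)cc(F)cc1F), which can react only at carbon and only once, to give racemic 1-hydroxy-1-(2,4,6-trifluorophenyl)hexadecan-3-one F3. Oxidation of the benzylic alcohol with Dess–Martin periodinane in CH2Cl2 gives 4 and removes the transient stereocentre.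

Step 4. The benzyl cation may escape the scavenger and alkylate the electron-rich ring A at C6 or C8, or the non-chelated C7 ether may be cleaved incompletely. The fallback changes the ether so that no stabilised cation is released; it sets out from 5 and comes back at 10. Difluoride 5 is treated with NaOMe in MeOH–DMF to give 5,7-dimethoxy-2-tridecylchromone F4, and both methyl ethers are cleaved with excess BBr3 in CH2Cl2 (−78 °C → room temperature) to give 10 after aqueous work-up.

**Further compounds**
F1 | step 3 | benzyl 2,4-bis(benzyloxy)-6-fluorobenzoate | O=C(OCc1ccccc1)c1c(F)cc(OCc2ccccc2)cc1OCc1ccccc1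
F2 | step 3 | 1-[2,4-bis(benzyloxy)-6-fluorophenyl]hexadecane-1,3-dione | CCCCCCCCCCCCCC(=O)CC(=O)c1c(F)cc(OCc2ccccc2)cc1OCc1ccccc1
F3 | step 1 | 1-hydroxy-1-(2,4,6-trifluorophenyl)hexadecan-3-one (racemic) | CCCCCCCCCCCCCC(=O)CC(O)c1c(F)cc(F)cc1F
F4 | step 4 | 5,7-dimethoxy-2-tridecylchromone | CCCCCCCCCCCCCc1cc(=O)c2c(OC)cc(OC)cc2o1
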